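The plan rests on ring B, where quaternary C10 and tertiary C9 are the β- and α-carbons of a C8 carbonyl, with the C5 stereocentre next to C10. One telescoped operation adds a silyloxypropyl copper reagent to C10 of an enantiopure 3-methylcyclohexenone, anti to its C5 acetate arm, and allylates the unmasked C8 enolate at C9; this forms C1–C10 and C9–C11 and sets both centres from C5 alone. The precursor is the S-configured 4-(tert-butoxycarbonylmethyl)-3-methylcyclohex-2-enone, made by organocatalytic Michael/aldol annulation, β-methylation and dehydrogenation. Afterwards the ketone becomes the C7=C8 methyl alkene, the two arms are joined into ring A, C4 is methylated, and the allyl group is extended to the Z-enoic acid before angeloylation.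

Key step: step 5

Remark: labdane numbering is used for all intermediates, monocyclic ones included (ring A: C1–C5, C10; ring B: C5–C10; side chain C11–C16; C17 on C8; C18 equatorial and C19 axial on C4; C20 on C10); the bicyclic compounds belong to the normal labdane series (5α-H, 9α-H, 10β-CH3).

Remark: the sense of induction in step 1 is assigned from the usual steric model of diarylprolinol ethers (attack on the enamine face remote from the diarylmethyl group); the antipodal catalyst would be used if the assignment proved reversed.

Remark: the starting materials of the route are taken to be catalogue compounds.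

Step 1
Reactants: 1 tert-butyl 4-oxobutanoate; 2 but-3-en-2-one (methyl vinyl ketone)
Product: 4 tert-butyl 2-[(1S)-4-oxocyclohex-2-en-1-yl]acetate, via keto aldehyde 3 (not isolated)
Conditions: (S)-2-[methoxy(diphenyl)methyl]pyrrolidine (5 mol %), ethyl 3,4-dihydroxybenzoate (20 mol %), neat, 4 °C; then LiOH (0.5 equiv), iPrOH, 25 °C
Reagents that add atoms: none
Why: Enamine-catalysed asymmetric Michael addition of the aldehyde to the enone, in which the diarylmethyl group of the S-configured pyrrolidine blocks one face of the E-enamine so that the new centre (later C5) should form with S configuration, is followed by base-mediated intramolecular aldol condensation of the methyl ketone onto the aldehyde, a sequence well established for 4-substituted cyclohex-2-enones.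

Step 2
Reactants: 4 tert-butyl 2-[(1S)-4-oxocyclohex-2-en-1-yl]acetate
Product: 5 tert-butyl 2-[(1S,2S)-2-methyl-4-(trimethylsilyloxy)cyclohex-3-en-1-yl]acetate
Conditions: MeLi, CuI (gives Me2CuLi, 1.3 equiv), Me3SiCl (2 equiv), THF, −78 °C; Et3N, pentane, cold aqueous NaHCO3
Reagents that add atoms: lithium dimethylcuprate, [Li+].C[Cu-]C; chlorotrimethylsilane, C[Si](C)(C)Cl
Why: Silyl-accelerated Gilman conjugate addition delivers the methyl that becomes C20 and traps the enolate on oxygen; the methyl should enter trans to the C5 arm, but this carbon returns to sp2 in step 3, so its configuration does not matter.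

Step 3
Reactants: 5 tert-butyl 2-[(1S,2S)-2-methyl-4-(trimethylsilyloxy)cyclohex-3-en-1-yl]acetate
Product: 6 tert-butyl 2-[(1S)-2-methyl-4-oxocyclohex-2-en-1-yl]acetate
Conditions: Pd(OAc)2 (10 mol %), O2 (1 atm), DMSO, 25 °C
Reagents that add atoms: none
Why: Saegusa–Ito dehydrogenation, in which the C9-bound divalent palladium enolate can undergo β-hydride elimination only towards C10, regenerates the enone now carrying the β-methyl group and leaves the γ-stereocentre C5 untouched.

Step 4
Reactants: 7 (3-bromopropoxy)(tert-butyl)dimethylsilane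
Product: 8 [3-(tert-butyldimethylsilyloxy)propyl]magnesium bromide (titrated THF solution, used as such)
Conditions: Mg turnings, cat. 1,2-dibromoethane, THF, 25–40 °C
Reagents that add atoms: magnesium, [Mg]
Why: Direct insertion of magnesium into the primary C–Br bond (Grignard formation) is routine for silyl-protected 3-bromopropanol and creates no stereocentre.

Step 5
Reactants: 6 tert-butyl 2-[(1S)-2-methyl-4-oxocyclohex-2-en-1-yl]acetate; 8 [3-(tert-butyldimethylsilyloxy)propyl]magnesium bromide; 9 3-iodoprop-1-ene (allyl iodide)
Product: 13 tert-butyl 2-[(1S,2S,3R)-2-[3-(tert-butyldimethylsilyloxy)propyl]-2-methyl-4-oxo-3-(prop-2-en-1-yl)cyclohexyl]acetate, via silyl enol ether 10 (not isolated), via sulfonium enolate 11 (not isolated), via C9-epimeric ketone 12 (not isolated)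
Conditions: 8 (1.5 equiv), CuBr·SMe2 (10 mol %), Me3SiCl (2 equiv), HMPA (2 equiv), THF, −78 °C; Et3N, pentane, filtration, concentration (solvent switch, crude 10 carried on at once); then 9 (3 equiv), tris(dimethylamino)sulfonium difluorotrimethylsilicate (1.1 equiv), THF, −78 → −30 °C; then NaOMe (0.2 equiv), MeOH, 0 → 25 °C
Reagents that add atoms: none
Why: The Grignard reagent and catalytic CuBr·SMe2 form a monovalent copper ate complex which, activated by Me3SiCl/HMPA, adds to C10 of the enone while the C8 enolate is silylated to 10; fluoride then removes the trimethylsilyl group and the sulfonium enolate 11 is alkylated at C9 by allyl iodide in an SN2 step, fluoride being preferred to an alkyllithium because the tert-butyl ester must survive. The closest known reaction types are the silyl-assisted copper-catalysed conjugate addition to 4-substituted 3-methylcyclohexenones and the fluoride-mediated regiospecific alkylation of silyl enol ethers. No ring is closed; two C–C bonds (C1–C10 and C9–C11) are formed. C10 is controlled by the C5 stereocentre, since the nucleophile enters axially on the face opposite the acetate arm, so that the chain ends trans and the methyl cis to that arm. C9 is controlled thermodynamically: whatever mixture of 12 and 13 the alkylation gives, catalytic methoxide equilibrates this α-centre towards 13, the epimer with allyl, C10 chain and C5 arm all equatorial and only the C10 methyl axial, and residual 12 is separated and equilibrated again. The step needs 1,4- rather than 1,2-addition (secured by copper and silyl activation) and retention of enolate regiochemistry with C-alkylation (secured by the regiodefined enol ether, low temperature and excess soft iodide), and it leaves the ester and the primary silyl ether untouched.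

Step 6
Reactants: 13 tert-butyl 2-[(1S,2S,3R)-2-[3-(tert-butyldimethylsilyloxy)propyl]-2-methyl-4-oxo-3-(prop-2-en-1-yl)cyclohexyl]acetate
Product: 14 enol triflate of 13: tert-butyl 2-[6-[3-(tert-butyldimethylsilyloxy)propyl]-6-methyl-5-(prop-2-en-1-yl)-4-(trifluoromethanesulfonyloxy)cyclohex-3-en-1-yl]acetate (C7=C8 double bond; C5, C9 and C10 as in 13)
Conditions: LiN(SiMe3)2 (1.1 equiv), PhNTf2 (1.2 equiv), THF, −78 → 0 °C
Reagents that add atoms: N-phenylbis(trifluoromethanesulfonimide), O=S(=O)(N(c1ccccc1)S(=O)(=O)C(F)(F)F)C(F)(F)F
Why: Kinetic enolate formation takes place at the ketone rather than the less acidic ester and at the accessible C7 methylene rather than the neopentyl C9 methine, and O-sulfonylation (enol triflate synthesis) then fixes the C7=C8 double bond without touching the C9 configuration.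

Step 7
Reactants: 14 enol triflate of 13
Product: 15 tert-butyl 2-[6-[3-(tert-butyldimethylsilyloxy)propyl]-4,6-dimethyl-5-(prop-2-en-1-yl)cyclohex-3-en-1-yl]acetate (C8-methyl C7=C8 alkene; C5, C9 and C10 as in 13)
Conditions: MeZnCl (2 equiv), Pd(PPh3)4 (5 mol %), THF, 25 → 50 °C
Reagents that add atoms: chloro(methyl)zinc, C[Zn]Cl
Why: Negishi cross-coupling (oxidative addition of the alkenyl triflate to zerovalent palladium, transmetalation from zinc, reductive elimination) replaces the triflate by the C17 methyl with the double bond held at C7=C8, and the organozinc reagent tolerates the ester, the silyl ether and the terminal alkene.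

Step 8
Reactants: 15 C8-methyl alkene silyl ether
Product: 16 tert-butyl 2-[6-(3-hydroxypropyl)-4,6-dimethyl-5-(prop-2-en-1-yl)cyclohex-3-en-1-yl]acetate (same configuration)
Conditions: Bu4NF, THF, 25 °C
Reagents that add atoms: none
Why: Fluoride-induced cleavage of the primary silyl ether (desilylation) is selective because no other group in 15 is fluoride-labile.

Step 9
Reactants: 16 primary alcohol
Product: 17 tert-butyl 2-[6-(3-bromopropyl)-4,6-dimethyl-5-(prop-2-en-1-yl)cyclohex-3-en-1-yl]acetate (same configuration)
Conditions: CBr4, PPh3, CH2Cl2, 0 °C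
Reagents that add atoms: tetrabromomethane, BrC(Br)(Br)Br
Why: Appel bromination converts the primary alcohol through its oxyphosphonium ion by SN2 attack of bromide under neutral conditions that spare the tert-butyl ester and both alkenes.

Step 10
Reactants: 17 primary bromide
Product: 18 tert-butyl 14,15,16,18-tetranorlabda-7,12-dien-19-oate (trans-decalin; C4 epimers)
Conditions: LiN(iPr)2 (1.2 equiv), THF–DMPU, −78 → 25 °C
Reagents that add atoms: none
Why: Intramolecular ester-enolate alkylation (6-exo-tet SN2 with the enolate exocyclic to the new ring) joins C4 to C3, and since the C5 arm and the C10 chain are trans-diequatorial on ring B, ring A can only close as the trans-decalin; the C4 configuration is left undefined because it is enolised again in step 11.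

Step 11
Reactants: 18 tert-butyl 14,15,16,18-tetranorlabda-7,12-dien-19-oate
Product: 19 tert-butyl 14,15,16-trinorlabda-7,12-dien-19-oate (C4: methyl α-equatorial, ester β-axial)
Conditions: LiN(iPr)2 (1.5 equiv), THF–DMPU, −78 → 0 °C, MeI, −78 → 0 °C
Reagents that add atoms: iodomethane, CI
Why: In this ester-enolate alkylation iodomethane should approach the exocyclic enolate from the α face, because the β face is screened by the 1,3-diaxially disposed C10 methyl, which places the new methyl (C18) equatorial and the ester carbon (C19) axial as in the target.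

Step 12
Reactants: 19 tert-butyl 14,15,16-trinorlabda-7,12-dien-19-oate
Product: 21 tert-butyl 13-hydroxy-14,15,16-trinorlabd-7-en-19-oate, via alkylborane 20 (not isolated)
Conditions: 9-borabicyclo[3.3.1]nonane (1.5 equiv), THF, 0 → 25 °C; then NaOH, H2O2, 0 → 25 °C
Reagents that add atoms: hydrogen peroxide, OO
Why: In this hydroboration–oxidation the bulky dialkylborane adds anti-Markovnikov to the monosubstituted alkene only, leaving the trisubstituted C7=C8 bond, and oxidation with retention gives the C13 primary alcohol while the hindered tert-butyl ester survives the basic peroxide.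

Step 13
Reactants: 21 tert-butyl 13-hydroxy-14,15,16-trinorlabd-7-en-19-oate
Product: 22 tert-butyl 13-oxo-14,15,16-trinorlabd-7-en-19-oate (aldehyde)
Conditions: Dess–Martin periodinane, CH2Cl2, 25 °C
Reagents that add atoms: none
Why: Dess–Martin oxidation converts the primary alcohol into the aldehyde under mild conditions without over-oxidation or alkene migration.

Step 14
Reactants: 22 tert-butyl 13-oxo-14,15,16-trinorlabd-7-en-19-oate
Product: 23 tert-butyl 15,16-dinorlabd-7-en-13-yn-19-oate (terminal alkyne)
Conditions: dimethyl (1-diazo-2-oxopropyl)phosphonate (1.5 equiv), K2CO3 (2 equiv), MeOH, 0 → 25 °C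
Reagents that add atoms: dimethyl (1-diazo-2-oxopropyl)phosphonate, CC(=O)C(=[N+]=[N-])P(=O)(OC)OC
Why: The Ohira–Bestmann variant of the Seyferth–Gilbert homologation turns the aldehyde into the terminal alkyne (C13≡C14) under mild carbonate conditions that the fully substituted C19 ester tolerates.

Step 15
Reactants: 23 tert-butyl 15,16-dinorlabd-7-en-13-yn-19-oate
Product: 24 15,16-dinorlabd-7-en-13-yn-19-ol
Conditions: LiAlH4, THF, 0 → 65 °C; aqueous NaOH work-up
Reagents that add atoms: none
Why: Hydride reduction of the hindered ester with LiAlH4 in warm THF gives the neopentyl C19 alcohol, while isolated alkynes and alkenes are inert to this reagent.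

Step 16
Reactants: 24 15,16-dinorlabd-7-en-13-yn-19-ol
Product: 26 19-hydroxy-16-norlabd-7-en-13-yn-15-oic acid, via dilithium carbonate carboxylate 25 (not isolated)
Conditions: n-BuLi (2.3 equiv), THF, −78 → 0 °C; then CO2 (gas), −78 → 25 °C; then 1 M HCl
Reagents that add atoms: carbon dioxide, O=C=O
Why: Double deprotonation gives the alkoxide–acetylide, whose carbon terminus is carboxylated by CO2 (acetylide carboxylation), and the O-carbonate formed at C19 loses CO2 on acidification, so the alcohol needs no protecting group.

Step 17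
Reactants: 26 19-hydroxy-16-norlabd-7-en-13-yn-15-oic acid
Product: 27 prop-2-en-1-yl 19-hydroxy-16-norlabd-7-en-13-yn-15-oate
Conditions: allyl bromide (1.2 equiv), KHCO3 (1.5 equiv), DMF, 25 °C
Reagents that add atoms: 3-bromoprop-1-ene, C=CCBr
Why: Carboxylate O-alkylation (SN2) with allyl bromide under weak base is chemoselective over the hindered neopentyl alcohol and installs an ester that can later be removed without acid or base.

Step 18
Reactants: 27 prop-2-en-1-yl 19-hydroxy-16-norlabd-7-en-13-yn-15-oate
Product: 28 prop-2-en-1-yl (13Z)-19-hydroxylabda-7,13-dien-15-oate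
Conditions: MeLi, CuI (gives Me2CuLi, 3 equiv), THF, −78 °C; MeOH quench at −78 °C
Reagents that add atoms: lithium dimethylcuprate, [Li+].C[Cu-]C
Why: Syn-carbocupration (conjugate addition of the Gilman reagent) across the ynoate, followed by protonation of the alkenylcopper with retention at −78 °C, puts the new methyl and the C14 hydrogen cis, so that C12 and the ester are cis (13Z); one equivalent of reagent is consumed by the hydroxyl group.

Step 19
Reactants: 28 prop-2-en-1-yl (13Z)-19-hydroxylabda-7,13-dien-15-oate; 29 (Z)-2-methylbut-2-enoic acid (angelic acid)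
Product: 31 prop-2-en-1-yl (13Z)-19-[(2Z)-2-methylbut-2-enoyloxy]labda-7,13-dien-15-oate, via mixed anhydride 30 (not isolated)
Conditions: 29 (3 equiv), 2,4,6-trichlorobenzoyl chloride (3 equiv), Et3N, toluene, 25 °C; then 28, toluene, 80 °C
Reagents that add atoms: none
Why: In this Yamaguchi-type esterification the alcohol attacks the less hindered angeloyl carbonyl of the mixed anhydride, and the absence of a nucleophilic catalyst avoids the addition–elimination pathway that would isomerise the Z-configured acyl group to its E isomer.

Step 20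
Reactants: 31 prop-2-en-1-yl (13Z)-19-[(2Z)-2-methylbut-2-enoyloxy]labda-7,13-dien-15-oate
Product: 32 (13Z)-19-[(2Z)-2-methylbut-2-enoyloxy]labda-7,13-dien-15-oic acid (target)
Conditions: Pd(PPh3)4 (5 mol %), morpholine (5 equiv), THF, 25 °C; aqueous citric acid work-up
Reagents that add atoms: none
Why: In this Tsuji–Trost deallylation zerovalent palladium ionises the allyl ester to a π-allyl complex that is captured by morpholine, freeing the acid under neutral conditions that leave the angelate, the 13Z enoate and the C7=C8 alkene unchanged.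

Compound list
1 | tert-butyl 4-oxobutanoate | CC(C)(C)OC(=O)CCC=O | starting material
2 | but-3-en-2-one | CC(=O)C=C | starting material
3 | tert-butyl (3S)-3-formyl-6-oxoheptanoate (keto aldehyde) | CC(C)(C)OC(=O)C[C@@H](C=O)CCC(C)=O | intermediate (not isolated)
4 | tert-butyl 2-[(1S)-4-oxocyclohex-2-en-1-yl]acetate | CC(C)(C)OC(=O)C[C@@H]1CCC(=O)C=C1 | intermediate
5 | tert-butyl 2-[(1S,2S)-2-methyl-4-(trimethylsilyloxy)cyclohex-3-en-1-yl]acetate | CC(C)(C)OC(=O)C[C@@H]1CCC(O[Si](C)(C)C)=C[C@H]1C | intermediate
6 | tert-butyl 2-[(1S)-2-methyl-4-oxocyclohex-2-en-1-yl]acetate | CC(C)(C)OC(=O)C[C@@H]1CCC(=O)C=C1C | intermediate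
7 | (3-bromopropoxy)(tert-butyl)dimethylsilane | CC(C)(C)[Si](C)(C)OCCCBr | starting material
8 | [3-(tert-butyldimethylsilyloxy)propyl]magnesium bromide | CC(C)(C)[Si](C)(C)OCCC[Mg]Br | intermediate
9 | 3-iodoprop-1-ene | C=CCI | starting material
10 | tert-butyl 2-[(1S,2S)-2-[3-(tert-butyldimethylsilyloxy)propyl]-2-methyl-4-(trimethylsilyloxy)cyclohex-3-en-1-yl]acetate (silyl enol ether) | CC(C)(C)OC(=O)C[C@@H]1CCC(O[Si](C)(C)C)=C[C@@]1(C)CCCO[Si](C)(C)C(C)(C)C | intermediate (not isolated)
11 | tris(dimethylamino)sulfonium enolate of the C8 ketone (C8–O−, C8=C9) | CC(C)(C)OC(=O)C[C@@H]1CCC([O-])=C[C@@]1(C)CCCO[Si](C)(C)C(C)(C)C.CN(C)[S+](N(C)C)N(C)C | intermediate (not isolated)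
12 | tert-butyl 2-[(1S,2S,3S)-2-[3-(tert-butyldimethylsilyloxy)propyl]-2-methyl-4-oxo-3-(prop-2-en-1-yl)cyclohexyl]acetate (C9 epimer) | CC(C)(C)OC(=O)C[C@@H]1CCC(=O)[C@@H](CC=C)[C@@]1(C)CCCO[Si](C)(C)C(C)(C)C | intermediate (not isolated)
13 | tert-butyl 2-[(1S,2S,3R)-2-[3-(tert-butyldimethylsilyloxy)propyl]-2-methyl-4-oxo-3-(prop-2-en-1-yl)cyclohexyl]acetate | CC(C)(C)OC(=O)C[C@@H]1CCC(=O)[C@H](CC=C)[C@@]1(C)CCCO[Si](C)(C)C(C)(C)C | intermediate
14 | tert-butyl 2-[6-[3-(tert-butyldimethylsilyloxy)propyl]-6-methyl-5-(prop-2-en-1-yl)-4-(trifluoromethanesulfonyloxy)cyclohex-3-en-1-yl]acetate (C5, C9, C10 as in 13) | CC(C)(C)OC(=O)C[C@@H]1CC=C(OS(=O)(=O)C(F)(F)F)[C@H](CC=C)[C@@]1(C)CCCO[Si](C)(C)C(C)(C)C | intermediate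
15 | tert-butyl 2-[6-[3-(tert-butyldimethylsilyloxy)propyl]-4,6-dimethyl-5-(prop-2-en-1-yl)cyclohex-3-en-1-yl]acetate (same configuration) | CC(C)(C)OC(=O)C[C@@H]1CC=C(C)[C@H](CC=C)[C@@]1(C)CCCO[Si](C)(C)C(C)(C)C | intermediate
16 | tert-butyl 2-[6-(3-hydroxypropyl)-4,6-dimethyl-5-(prop-2-en-1-yl)cyclohex-3-en-1-yl]acetate (same configuration) | CC(C)(C)OC(=O)C[C@@H]1CC=C(C)[C@H](CC=C)[C@@]1(C)CCCO | intermediate
17 | tert-butyl 2-[6-(3-bromopropyl)-4,6-dimethyl-5-(prop-2-en-1-yl)cyclohex-3-en-1-yl]acetate (same configuration) | CC(C)(C)OC(=O)C[C@@H]1CC=C(C)[C@H](CC=C)[C@@]1(C)CCCBr | intermediate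
18 | tert-butyl 14,15,16,18-tetranorlabda-7,12-dien-19-oate (C4 epimers) | CC(C)(C)OC(=O)C1CCC[C@]2(C)[C@@H](CC=C)C(C)=CC[C@@H]12 | intermediate
19 | tert-butyl 14,15,16-trinorlabda-7,12-dien-19-oate | CC(C)(C)OC(=O)[C@@]1(C)CCC[C@]2(C)[C@@H](CC=C)C(C)=CC[C@@H]12 | intermediate
20 | B-alkyl-9-borabicyclo[3.3.1]nonane adduct of 19 at C13 (alkylborane) | CC(C)(C)OC(=O)[C@@]1(C)CCC[C@]2(C)[C@@H](CCCB3C4CCCC3CCC4)C(C)=CC[C@@H]12 | intermediate (not isolated)
21 | tert-butyl 13-hydroxy-14,15,16-trinorlabd-7-en-19-oate | CC(C)(C)OC(=O)[C@@]1(C)CCC[C@]2(C)[C@@H](CCCO)C(C)=CC[C@@H]12 | intermediate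
22 | tert-butyl 13-oxo-14,15,16-trinorlabd-7-en-19-oate | CC(C)(C)OC(=O)[C@@]1(C)CCC[C@]2(C)[C@@H](CCC=O)C(C)=CC[C@@H]12 | intermediate
23 | tert-butyl 15,16-dinorlabd-7-en-13-yn-19-oate | CC(C)(C)OC(=O)[C@@]1(C)CCC[C@]2(C)[C@@H](CCC#C)C(C)=CC[C@@H]12 | intermediate
24 | 15,16-dinorlabd-7-en-13-yn-19-ol | OC[C@@]1(C)CCC[C@]2(C)[C@@H](CCC#C)C(C)=CC[C@@H]12 | intermediate
25 | dilithium salt of the C19 O-carbonate and C15 carboxylate of 24 | [Li+].[Li+].[O-]C(=O)OC[C@@]1(C)CCC[C@]2(C)[C@@H](CCC#CC([O-])=O)C(C)=CC[C@@H]12 | intermediate (not isolated)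
26 | 19-hydroxy-16-norlabd-7-en-13-yn-15-oic acid | OC[C@@]1(C)CCC[C@]2(C)[C@@H](CCC#CC(=O)O)C(C)=CC[C@@H]12 | intermediate
27 | prop-2-en-1-yl 19-hydroxy-16-norlabd-7-en-13-yn-15-oate | OC[C@@]1(C)CCC[C@]2(C)[C@@H](CCC#CC(=O)OCC=C)C(C)=CC[C@@H]12 | intermediate
28 | prop-2-en-1-yl (13Z)-19-hydroxylabda-7,13-dien-15-oate | OC[C@@]1(C)CCC[C@]2(C)[C@@H](CC/C(C)=C\C(=O)OCC=C)C(C)=CC[C@@H]12 | intermediate
29 | (Z)-2-methylbut-2-enoic acid (angelic acid) | C/C=C(/C)C(=O)O | starting material
30 | (Z)-2-methylbut-2-enoic 2,4,6-trichlorobenzoic anhydride | C/C=C(/C)C(=O)OC(=O)c1c(Cl)cc(Cl)cc1Cl | intermediate (not isolated)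
31 | prop-2-en-1-yl (13Z)-19-[(2Z)-2-methylbut-2-enoyloxy]labda-7,13-dien-15-oate | C/C=C(/C)C(=O)OC[C@@]1(C)CCC[C@]2(C)[C@@H](CC/C(C)=C\C(=O)OCC=C)C(C)=CC[C@@H]12 | intermediate
32 | (13Z)-19-[(2Z)-2-methylbut-2-enoyloxy]labda-7,13-dien-15-oic acid | C/C=C(/C)C(=O)OC[C@@]1(C)CCC[C@]2(C)[C@@H](CC/C(C)=C\C(=O)O)C(C)=CC[C@@H]12 | target

Total step count: 20. Longest linear sequence: 19 steps (steps 1–3 and 5–20; step 4 prepares the Grignard reagent).

Steps most likely to fail

Step 5. While alkylation at the neopentyl C9 is slow, proton exchange between the free enolate and ketone already formed could move the enolate to C7 and cause double allylation; in addition, the equilibrium at C9 may leave a sizeable share of the epimer. The fallback sets out from silyl enol ether 10, this time purified on triethylamine-deactivated silica, and replaces the free enolate by a Tsuji–Trost allylation (allyl methyl carbonate, Pd2(dba)3, 1,2-bis(diphenylphosphino)ethane, THF, 65 °C). Methoxide released from the carbonate removes the silyl group and the palladium-bound enolate couples at once with the π-allyl ligand, so no free enolate accumulates. The same NaOMe/MeOH equilibration follows, epimer 12 is separated and resubmitted to it, and the route is rejoined at 13. No compound outside the list is made (F0).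

Step 11. Slow enolisation of the hindered ring ester, or insufficient facial discrimination of a small electrophile, would leave unreacted ester or give the C4 epimer.

Step 19. Isomerisation of the angeloyl unit to its E isomer during activation, or sluggish acylation of the axial neopentyl alcohol, would erode geometry or conversion. The fallback sets out from 28 and builds the Z-configured acyl group on the alcohol instead of transferring it. Steglich esterification with 2-[bis(2,2,2-trifluoroethoxy)phosphoryl]propanoic acid (dicyclohexylcarbodiimide, 4-dimethylaminopyridine, CH2Cl2) gives the phosphonopropanoate F1. Still–Gennari olefination with acetaldehyde (KN(SiMe3)2, 18-crown-6, THF, −78 °C) then gives the (Z)-2-methylbut-2-enoate, and the route is rejoined at 31.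

Further compounds
F0 | step 5 | none | none
F1 | step 19 | prop-2-en-1-yl (13Z)-19-[2-[bis(2,2,2-trifluoroethoxy)phosphoryl]propanoyloxy]labda-7,13-dien-15-oate | CC(C(=O)OC[C@@]1(C)CCC[C@]2(C)[C@@H](CC/C(C)=C\C(=O)OCC=C)C(C)=CC[C@@H]12)P(=O)(OCC(F)(F)F)OCC(F)(F)F
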